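**Retrosynthetic overview**

- Feature: ring B, the benzene ring of the chromene, carries oxygen on C5, C7 and C8a in a 1,3,5 pattern and shares the C4a–C8a bond with the dimethylpyran. This is the atom pattern of a 4-alkoxy-2-pyrone fused to that same pyran (lactone carbonyl = C5, enol-ether carbon = C8a, ring-oxygen carbon = C7).
- Disconnections, last to first: C8–acetyl bond (Friedel–Crafts); C5–C6 bond of ring B (methoxide opening of pyrano[4,3-b]pyran-5-one 14, then Claisen recyclisation); 2H-pyran ring (Knoevenagel/oxa-6π annulation of hydroxypyrone 11 with 3-methylbut-2-enal); pyrone ring (acylketene cyclisation of dioxinone 9); ring A–CH2 bond (Michael addition of propanoylfilicinic acid 3 to vinyl ketone 8).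
- Ring order: ring A (gem-dimethylation of flopropione), 2-pyrone, 2H-pyran, then benzene ring B at the expense of the pyrone. The acetyl group comes last because an acetyl on C8 of 14 would offer its own methyl group as a competing Claisen nucleophile.

Key step: step 7

Remark: the target has no stereocentre. Ring A is an enolised β-triketone drawn throughout in the tautomer of the target SMILES, and its tautomers count as one compound. RA stands for the ring A substituent 2,4-dihydroxy-3,3-dimethyl-6-oxo-5-propanoylcyclohexa-1,4-dien-1-yl. Ring B is numbered as a chromene and 14 as a pyrano[4,3-b]pyran, so C5, C7 and C8 keep their numbers through the key step.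

**Route**

Step 1
Reactants: 1 flopropione (1-(2,4,6-trihydroxyphenyl)propan-1-one)
Product: 3 propanoylfilicinic acid (3,5-dihydroxy-4,4-dimethyl-2-propanoylcyclohexa-2,5-dien-1-one), via C-methylflopropione 2 (not isolated)
Conditions: NaOMe (3 equiv), MeI (2.2 equiv), MeOH, 0 °C to rt; 1 M HCl
Reagents that add atoms: iodomethane, SMILES CI
Why: Dearomatising double C-methylation of the acylphloroglucinol anion should place both methyl groups on one unsubstituted ring carbon, since the mono-methylated carbon of 2 stays the most nucleophilic site and the resulting vinylogous acid anion of 3 is a poorer nucleophile; no stereocentre is formed.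

Step 2
Reactants: 4 2,2,6-trimethyl-4H-1,3-dioxin-4-one; 5 acrolein
Product: 7 6-(2-hydroxybut-3-en-1-yl)-2,2-dimethyl-4H-1,3-dioxin-4-one (racemic), via lithium dienolate 6 (not isolated)
Conditions: LiN(iPr)2 (1.1 equiv, commercial solution), THF, −78 °C; then 5, −78 °C; AcOH quench
Reagents that add atoms: none
Why: Kinetic deprotonation of the dioxinone methyl group and vinylogous aldol 1,2-addition of the lithium dienolate through its γ-carbon to acrolein should give the allylic alcohol, whose carbinol stereocentre forms racemic and is removed by the oxidation in step 3.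

Step 3
Reactants: 7 6-(2-hydroxybut-3-en-1-yl)-2,2-dimethyl-4H-1,3-dioxin-4-one
Product: 8 2,2-dimethyl-6-(2-oxobut-3-en-1-yl)-4H-1,3-dioxin-4-one
Conditions: Dess–Martin periodinane (1.2 equiv), CH2Cl2, 0 °C to rt; used at once
Reagents that add atoms: none
Why: Dess–Martin oxidation of an allylic alcohol should give the vinyl ketone under nearly neutral conditions that leave the dioxinone untouched.

Step 4
Reactants: 3 propanoylfilicinic acid; 8 2,2-dimethyl-6-(2-oxobut-3-en-1-yl)-4H-1,3-dioxin-4-one
Product: 9 6-[4-(RA)-2-oxobutyl]-2,2-dimethyl-4H-1,3-dioxin-4-one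
Conditions: Et3N (0.2 equiv), MeCN, 0 °C to rt; slow addition of 8 to 3 (1.3 equiv)
Reagents that add atoms: none
Why: Michael addition of the soft, strongly acidic cyclic β-triketone through C6, its only ring CH, to an unhindered vinyl ketone should proceed under catalytic amine, where the far less acidic methylene of 8 stays protonated; no stereocentre is formed.

Step 5
Reactants: 9 6-[4-(RA)-2-oxobutyl]-2,2-dimethyl-4H-1,3-dioxin-4-one
Product: 11 4-hydroxy-6-[2-(RA)ethyl]-2H-pyran-2-one, via acylketene 10 (not isolated)
Conditions: toluene (0.01 M), 110 °C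
Reagents that add atoms: none
Why: Retro-hetero-Diels–Alder loss of acetone from the dioxinone gives the acylketene, which the enol oxygen of the δ-ketone should capture in a six-membered lactonisation (the acylketene route to 4-hydroxy-2-pyrones), faster under high dilution than any intermolecular capture by ring A enols.

Step 6
Reactants: 11 4-hydroxy-6-[2-(RA)ethyl]-2H-pyran-2-one; 12 3-methylbut-2-enal
Product: 14 7-[2-(RA)ethyl]-2,2-dimethyl-2H,5H-pyrano[4,3-b]pyran-5-one, via alkylidene pyrandione 13 (not isolated)
Conditions: ethylenediammonium diacetate (0.2 equiv), MeOH, 50 °C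
Reagents that add atoms: none
Why: Amine-catalysed Knoevenagel condensation at C3 of the hydroxypyrone followed by oxa-6π electrocyclisation through the C4 oxygen (formal [3+3] annulation) should give one pyran orientation only, because ring A has no free carbon and the pyrone offers a single enol oxygen next to C3.

Step 7
Reactants: 14 7-[2-(RA)ethyl]-2,2-dimethyl-2H,5H-pyrano[4,3-b]pyran-5-one
Product: 17 6-[(5,7-dihydroxy-2,2-dimethyl-2H-chromen-6-yl)methyl]-3,5-dihydroxy-4,4-dimethyl-2-propanoylcyclohexa-2,5-dien-1-one (des-acetyl target), via ring-opened methyl ester 15 (not isolated), via diketone tautomer 16 (not isolated)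
Conditions: NaOMe (8 equiv), degassed MeOH, 65 °C, Ar; then cold 1 M HCl to pH 3
Reagents that add atoms: none
Why: Proposed new method: methoxide adds to the lactone carbonyl C5 of the 4-alkoxy-2-pyrone and the ring opens to methyl ester 15, in which C7 is now a ketone and the ester sits on the pyran double bond cis to the ketone chain; under equilibrating conditions the ketone also enolises toward the chain methylene that carries the ring A methylene (future C6), and this enolate attacks the ester carbonyl (future C5) in a Claisen (Dieckmann-type) condensation that expels methoxide to give diketone 16, which aromatises by enolisation to the 5,7-dihydroxychromene. The closest known reaction type is the alkoxide-induced opening of 4-oxygenated 6-acylmethyl-2-pyrones and Claisen recyclisation of the resulting polyketo esters to acylphloroglucinols, which has not been shown for a pyrone whose 4-oxygen is locked in a fused 2H-pyran and whose nucleophile is a plain alkyl ketone unmasked by the ring opening itself. Ring B closes in a 6-exo-trig mode, C6 onto C5, with the ester C=O exocyclic to the forming ring. No stereocentre results, since C6 of 16 becomes sp2 on aromatisation. The selectivity needed is closure through the chain α-carbon and not through C8: the C8 enolate is the more stable one but can only return to lactone 14 or form a four-membered ring, C4a has no hydrogen for an aldol alternative, and the aromatisation of 16 makes the six-membered closure irreversible. The 2H-pyran should stay closed because of its gem-dimethyl group and the ester conjugation, and ring A, fully deprotonated by the excess NaOMe, should be protected against retro-Michael loss and deacylation.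

Step 8
Reactants: 17 des-acetyl target
Product: 19 6-[(8-acetyl-5,7-dihydroxy-2,2-dimethyl-2H-chromen-6-yl)methyl]-3,5-dihydroxy-4,4-dimethyl-2-propanoylcyclohexa-2,5-dien-1-one (target), via difluoroboron chelate 18 (not isolated)
Conditions: Ac2O (1.5 equiv), BF3·OEt2 (3 equiv), EtOAc, 0 °C to rt; then NaOAc, MeOH/H2O, 50 °C
Reagents that add atoms: acetic anhydride, SMILES CC(=O)OC(C)=O
Why: Friedel–Crafts C-acylation of the phloroglucinol-type ring B should occur at C8, its only unsubstituted carbon, and the product is held as the difluoroboron chelate 18 between O7 and the acetyl oxygen, which blocks further acylation and is hydrolysed by the buffered aqueous methanol.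

**Compound list**

1 | flopropione, 1-(2,4,6-trihydroxyphenyl)propan-1-one | CCC(=O)c1c(O)cc(O)cc1O | starting material
2 | 1-(2,4,6-trihydroxy-3-methylphenyl)propan-1-one (C-methylflopropione, not isolated) | CCC(=O)c1c(O)cc(O)c(C)c1O | intermediate
3 | propanoylfilicinic acid, 3,5-dihydroxy-4,4-dimethyl-2-propanoylcyclohexa-2,5-dien-1-one | CCC(=O)C1=C(O)C(C)(C)C(O)=CC1=O | intermediate
4 | 2,2,6-trimethyl-4H-1,3-dioxin-4-one | CC1=CC(=O)OC(C)(C)O1 | starting material
5 | acrolein (prop-2-enal) | C=CC=O | starting material
6 | lithium 2,2-dimethyl-6-methylidene-6H-1,3-dioxin-4-olate (lithium dienolate of 4, not isolated) | [Li+].[O-]C1=CC(=C)OC(C)(C)O1 | intermediate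
7 | 6-(2-hydroxybut-3-en-1-yl)-2,2-dimethyl-4H-1,3-dioxin-4-one (racemic) | C=CC(O)CC1=CC(=O)OC(C)(C)O1 | intermediate
8 | 2,2-dimethyl-6-(2-oxobut-3-en-1-yl)-4H-1,3-dioxin-4-one | C=CC(=O)CC1=CC(=O)OC(C)(C)O1 | intermediate
9 | 6-[4-(RA)-2-oxobutyl]-2,2-dimethyl-4H-1,3-dioxin-4-one | CCC(=O)C1=C(O)C(C)(C)C(O)=C(CCC(=O)CC2=CC(=O)OC(C)(C)O2)C1=O | intermediate
10 | 7-(RA)hept-1-ene-1,3,5-trione (acylketene, not isolated) | CCC(=O)C1=C(O)C(C)(C)C(O)=C(CCC(=O)CC(=O)C=C=O)C1=O | intermediate
11 | 4-hydroxy-6-[2-(RA)ethyl]-2H-pyran-2-one | CCC(=O)C1=C(O)C(C)(C)C(O)=C(CCC2=CC(O)=CC(=O)O2)C1=O | intermediate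
12 | 3-methylbut-2-enal | CC(C)=CC=O | starting material
13 | 6-[2-(RA)ethyl]-3-(3-methylbut-2-en-1-ylidene)-2H-pyran-2,4(3H)-dione (either geometry at the exocyclic C=C, not isolated) | CCC(=O)C1=C(O)C(C)(C)C(O)=C(CCC2=CC(=O)C(=CC=C(C)C)C(=O)O2)C1=O | intermediate
14 | 7-[2-(RA)ethyl]-2,2-dimethyl-2H,5H-pyrano[4,3-b]pyran-5-one | CCC(=O)C1=C(O)C(C)(C)C(O)=C(CCC2=CC3=C(C=CC(C)(C)O3)C(=O)O2)C1=O | intermediate
15 | methyl 2,2-dimethyl-6-[4-(RA)-2-oxobutyl]-2H-pyran-5-carboxylate (not isolated) | CCC(=O)C1=C(O)C(C)(C)C(O)=C(CCC(=O)CC2=C(C(=O)OC)C=CC(C)(C)O2)C1=O | intermediate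
16 | 6-[(RA)methyl]-2,2-dimethyl-2H-chromene-5,7(6H,8H)-dione (racemic at C6, not isolated) | CCC(=O)C1=C(O)C(C)(C)C(O)=C(CC2C(=O)CC3=C(C=CC(C)(C)O3)C2=O)C1=O | intermediate
17 | 6-[(5,7-dihydroxy-2,2-dimethyl-2H-chromen-6-yl)methyl]-3,5-dihydroxy-4,4-dimethyl-2-propanoylcyclohexa-2,5-dien-1-one | CCC(=O)C1=C(O)C(C)(C)C(O)=C(Cc2c(O)cc3OC(C)(C)C=Cc3c2O)C1=O | intermediate
18 | difluoroboron chelate of 19, boron bound to O7 and the acetyl oxygen (not isolated) | CCC(=O)C1=C(O)C(C)(C)C(O)=C(Cc2c(O)c3C=CC(C)(C)Oc3c4c2O[B-](F)(F)[O+]=C4C)C1=O | intermediate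
19 | 6-[(8-acetyl-5,7-dihydroxy-2,2-dimethyl-2H-chromen-6-yl)methyl]-3,5-dihydroxy-4,4-dimethyl-2-propanoylcyclohexa-2,5-dien-1-one | CCC(=O)C1=C(O)C(C)(C)C(O)=C(Cc2c(O)c3c(c(C(C)=O)c2O)OC(C)(C)C=C3)C1=O | target

**Step count and risks**

Total step count: 8. Longest linear sequence: 7 steps (4 → 7 → 8 → 9 → 11 → 14 → 17 → 19); ring A joins after one step.

Steps most likely to fail:

1. Step 7 (key step). Possible failures:
   - Methoxide may add at C7 in a conjugate sense and open the pyrone the wrong way, to a carboxylate that cannot recyclise.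
   - Return to the lactone may outrun the Claisen closure, so that nothing is converted.
   - Methoxide may exchange at C8a and open the 2H-pyran.
   - The methylene bridge of the product may scramble in base by retro-Michael cleavage and recombination.

   Fallback, known chemistry, from 3 to 19: the classical methylene bridging of two acylphloroglucinol halves. Compound 3 is aminomethylated at C6 with dimethylmethylideneammonium iodide (Mannich reaction) to 6-[(dimethylamino)methyl]-3,5-dihydroxy-4,4-dimethyl-2-propanoylcyclohexa-2,5-dien-1-one F1. Purchased 2,4,6-trihydroxyacetophenone is condensed with 12 (ethylenediammonium diacetate or hot pyridine; Knoevenagel/oxa-6π), and the 8-acetyl regioisomer 1-(5,7-dihydroxy-2,2-dimethyl-2H-chromen-8-yl)ethan-1-one F2 is separated. Heating F1 with F2 in dioxane eliminates the amine, and C6 of F2, its only free ring carbon, adds to the methylene-trione so formed. This gives 19 directly and also bypasses step 8.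

2. Step 8. Possible failures:
   - Electrophilic attack on the electron-rich C3=C4 bond of the chromene, or its acid-induced oligomerisation.
   - O-acetylation of phenols and ring A enols without transfer to carbon.
   - Acid-induced cleavage of the methylene bridge.

   Fallback from 17 to 19, without Lewis acid: iodination at C8 with N-iodosuccinimide in MeCN at 0 °C gives the 8-iodo derivative of 17 F3. Stille coupling with tributyl(1-ethoxyvinyl)stannane and Pd(PPh3)4 in dioxane gives the 8-(1-ethoxyvinyl) derivative of 17 F4. Hydrolysis of the enol ether with dilute HCl in THF at rt gives 19.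

3. Step 4. Possible failures:
   - A second Michael addition at the now fully substituted ring A carbon.
   - Oligomerisation of the vinyl ketone through its own acidic methylene.
   - Ring–chain tautomerism of the adduct, followed by dehydration to a fused 4H-pyran on heating in step 5.

   Fallback from 3 to 11, replacing steps 2 to 5 by an acrylate/acetoacetate sequence: Michael addition of 3 to methyl acrylate (catalytic NaOMe, MeOH, reflux) gives methyl 3-(RA)propanoate F5. Saponification with LiOH in aqueous THF gives 3-(RA)propanoic acid F6. 1,1'-Carbonyldiimidazole in THF converts it into the acyl imidazolide 1-[3-(RA)propanoyl]imidazole F7. F7 is added to an excess of the dianion of methyl acetoacetate (NaH, then n-BuLi, THF, −78 to 0 °C; the excess absorbs the acidic protons of ring A) and gives methyl 7-(RA)-3,5-dioxoheptanoate F8. DBU in hot toluene lactonises F8 to 11.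

**Further compounds**

F1 | step 7 | 6-[(dimethylamino)methyl]-3,5-dihydroxy-4,4-dimethyl-2-propanoylcyclohexa-2,5-dien-1-one | CCC(=O)C1=C(O)C(C)(C)C(O)=C(CN(C)C)C1=O
F2 | step 7 | 1-(5,7-dihydroxy-2,2-dimethyl-2H-chromen-8-yl)ethan-1-one | CC(=O)c1c(O)cc(O)c2C=CC(C)(C)Oc12
F3 | step 8 | 6-[(5,7-dihydroxy-8-iodo-2,2-dimethyl-2H-chromen-6-yl)methyl]-3,5-dihydroxy-4,4-dimethyl-2-propanoylcyclohexa-2,5-dien-1-one | CCC(=O)C1=C(O)C(C)(C)C(O)=C(Cc2c(O)c(I)c3OC(C)(C)C=Cc3c2O)C1=O
F4 | step 8 | 6-{[8-(1-ethoxyethenyl)-5,7-dihydroxy-2,2-dimethyl-2H-chromen-6-yl]methyl}-3,5-dihydroxy-4,4-dimethyl-2-propanoylcyclohexa-2,5-dien-1-one | CCC(=O)C1=C(O)C(C)(C)C(O)=C(Cc2c(O)c(C(=C)OCC)c3OC(C)(C)C=Cc3c2O)C1=O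
F5 | step 4 | methyl 3-(RA)propanoate | CCC(=O)C1=C(O)C(C)(C)C(O)=C(CCC(=O)OC)C1=O
F6 | step 4 | 3-(RA)propanoic acid | CCC(=O)C1=C(O)C(C)(C)C(O)=C(CCC(=O)O)C1=O
F7 | step 4 | 1-[3-(RA)propanoyl]imidazole | CCC(=O)C1=C(O)C(C)(C)C(O)=C(CCC(=O)n2ccnc2)C1=O
F8 | step 4 | methyl 7-(RA)-3,5-dioxoheptanoate | CCC(=O)C1=C(O)C(C)(C)C(O)=C(CCC(=O)CC(=O)CC(=O)OC)C1=O
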